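## Structural features

- Compound 26 is built from three catechol-type benzene rings: ring B of a 2,3-dihydrobenzofuran, a 3,4-dihydroxyphenyl ring on C2, and the 3,4-dihydroxyphenyl ring of an (R)-3-aryllactic acid.
- All six positions of ring B differ. C7a bears O1, C7 a free hydroxyl, C6 and C5 hydrogen, C4 an (E)-propenoate arm, and C3a the ring carbon C3.
- The propenoate is esterified with the secondary hydroxyl of the lactic acid, whose own carboxyl group is free. The carboxyl group on C3 is a methyl ester, so the two carboxyl groups must be kept apart to the end.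
- C2 (S) and C3 (S) are direct neighbours in the five-membered ring and hold aryl and ester trans. The (R) centre of the side chain is remote from both and can be bought.
- The fragile points are:
  - the five air- and base-sensitive phenols;
  - the C3–H bond, which is alpha to the ester, benzylic and beta to O1, so base can epimerise it or open the ring by E1cB;
  - the C2–O1 bond, a para-oxygenated benzylic ether that acids can ionise;
  - the alpha-acyloxy ester centre of the side chain;
  - the cinnamate double bond, which excludes hydrogenolysis.
- The real difficulty is ring B. It carries four contiguous, different substituents (C3a, C4, C7, C7a) that aromatic substitution would not place cleanly, because C5, para to O1, is the naturally reactive position and C4 is not.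
- The key step uses two facts. The run C7a(O1)–C7(O)–C6(H)–C5(H) is the carbon side C3–C4–C5–C6 of a 3,4-dioxygenated pyridazine. C3a–C4 is a two-carbon unit that can be an alkyne already hanging from O1 through C2 and C3.

## Logic of the disconnections

**26 to 25.**
- Bonds cut: five phenolic O–benzyl bonds and one carboxyl O–benzyl bond.
- Reason: free phenols and a free acid cannot pass through bases, palladium and oxidants, and a single type of protecting group needs a single last step.
- Gain: every earlier intermediate is neutral and stable to air.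
- Demand: cleavage without hydrogen (alkene), without base (C3–H, side-chain centre), and without touching the methyl ester or C2–O1.

**25 to 21 and 24.**
- Bond cut: the aryl–vinyl bond at C4.
- Reason: it is the only C–C bond between the two halves, and each half carries its own stereochemistry.
- Gain: convergence, and the costly chiral side chain enters one step before the end.
- Demand: a halogen exactly on C4, a weak base, and E geometry.

**24 to 23 to 22.**
- Bonds cut: the acryloyl C–O bond and three O–benzyl bonds.
- Reason: the stereocentre is bought, and nothing is done at the stereogenic carbon.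
- Gain: two simple operations on a side branch.
- Demand: alkylation that leaves the secondary hydroxyl free, and acylation without racemisation.

**21 to 20 to 18 to 17.**
- Changes undone: the ester O–CH3 bond, the oxidation level of the carbon on C3, and the O–Si bond.
- Reason: an ester on C3 would make C3–H acidic during the basic and the hot steps, so the carbon travels as a silyl-protected CH2OH group.
- Gain: C3 is configurationally inert up to this point.
- Demand: an oxidation close to neutral pH that neither epimerises C3 nor expels O1.

**17 to 16.**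
- Bond exchanged: C4–I for C4–Si.
- Reason: silicon can sit on an alkyne and survive heat, whereas iodine cannot.
- Gain: the handle is placed by the ring construction itself.
- Demand: ipso attack must be faster than C–H iodination on three electron-rich rings.

**16 to 14 (through 15).**
- Bonds cut: C7a–C3a and C5–C4, with N2 re-inserted between C7a and C5.
- Reason: ring B becomes a pyridazine, and C3a–C4 becomes an alkyne on the O1–C2–C3 tether.
- Gain: two rings are removed, and all four substituents of ring B are traced to substituents that are simple to place on a diazine and on an alkyne.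
- Demand: a cycloaddition of an electron-rich diazine that must outrun thermal cleavage of the benzylic C2–O bond.

**14 to 10 and 12 (through 13).**
- Bond cut: O1–C7a, that is alkoxide oxygen to pyridazine C3.
- Reason: the C2–O bond is untouched, so the configuration is retained.
- Gain: an open-chain alcohol and a two-substituent heterocycle.
- Demand: substitution on a deactivated chloride without attack of the alkoxide on either silicon atom.

**12 to 11.**
- Bond cut: benzyl oxygen to pyridazine C4.
- Reason: the more electrophilic of the two chlorinated positions reacts first.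
- Gain: a commercial dichloride.
- Demand: clean mono-substitution at C4.

**10 to 7 and 8 (through 9).**
- Bond cut: C2–C3.
- Reason: both stereocentres arise in one C–C bond formation.
- Gain: an achiral aldehyde and a four-carbon piece with a single stereocentre.
- Demand: transfer of central to axial to central chirality, and anti selectivity.

**7 to 6 to 5.**
- Bonds cut: the O–S bond and the carbinol C–H bond.
- Reason: a ynone is an ideal substrate for catalytic asymmetric reduction.
- Gain: no stereocentre remains.
- Demand: the correct catalyst enantiomer and no base, because of the C–Si bond.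

**5 to 2 and 3 (through 4), and 2 to 1.**
- Bonds cut: the acyl–alkynyl bond and the O–Si bond.
- Gain: three commodity chemicals.
- Demand: mono-addition of the acetylide to an ester.

## Other disconnections considered

**Alternative 1:**

*Cut.* Both bonds that tie the C2–C3 unit to ring B are removed, C3–C3a and O1–C7a.

*Forward key step.* 1-Iodo-2-(methoxymethoxy)benzene A1 and the cis-glycidate methyl (2R,3R)-3-(2,2-dimethyl-1,3-benzodioxol-5-yl)oxirane-2-carboxylate A2 would be merged by a Catellani annulation (Pd(OAc)2, a biarylphosphine, norbornene, Cs2CO3). The aryl–norbornyl palladacycle would alkylate the free ortho carbon with the ester-bearing epoxide carbon under inversion. Norbornene would then leave, and the alkoxide would close O1–C7a by C–O reductive elimination to give the trans ester A3.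

*In its favour.*
- Two simple partners build the whole dihydrofuran ring in one operation.
- The methyl ester is present from the start, which would make steps 10 to 12 unnecessary. This is better than the chosen plan.
- The temperature is far lower than in step 8.
- The acetal protecting groups would spare a final Lewis acid.

*Against it here.*
- This annulation is established for epoxides attacked at an unhindered carbon. A2 is internal and offers a second carbon, benzylic to an electron-rich ring, where glycidates normally open.
- Hot carbonate base meets in A3 the acidic C3–H that the chosen plan hides until step 11.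
- Enantiopure A2 is harder to obtain than 7.
- A3 has hydrogen on C4. The propenoate arm would then need a directed C–H olefination through the free C3 acid, so hydrolysis and re-esterification give back the steps saved.

*Comparison.*
- Structure: the alternative solves the five-membered ring but not ring B, whereas the chosen plan solves both at once.
- Mechanism: inversion at one defined carbon is as clean a stereochemical device as the anti addition of step 5. The regiochemistry, however, rests on a preference of the epoxide, while in step 8 it is fixed by the tether.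
- Step economy: the two are about equal once the C4 arm is counted.

**Alternative 2:**

*Cut.* C3–C3a is cut, and the ester carbon is reconnected to C3a as the ketone of a six-membered ring. The precursor is the flavanone (2S)-8-acetoxy-5-bromo-2-(3,4-diacetoxyphenyl)chroman-4-one A4.

*Forward key step.* PhI(OAc)2 and H2SO4 in trimethyl orthoformate would turn A4 into its enol ether. Trivalent iodine would add at C3, and ring B carbon C4a would migrate from the former carbonyl carbon to C3 as iodobenzene leaves. The ring contracts and the methyl ester of A5 remains.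

*In its favour.*
- Oxidative contraction of flavanones to trans-2-aryl-2,3-dihydrobenzofuran-3-carboxylates is a known reaction type.
- One step delivers the ester, the trans relation and, with the bromine carried along, the C4 handle.
- Only C2 has to be set beforehand.
- Acetates come off without a Lewis acid.
- In step economy and in the mildness of the end game this is the better plan.

*Against it here.*
- The migrating carbon belongs to a ring deactivated by bromine and acetoxy and is flanked by the bromine.
- The usual leaks of this reaction compete: a shift of the C2 aryl group to C3, and plain dehydrogenation across C2–C3.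
- Aryl acetates are unlikely to stay in place in sulfuric acid and orthoformate.
- A4 must be one enantiomer, although flavanones racemise by reversible ring opening in acid or base.
- The crowded 5-bromo-8-oxy pattern is not a standard substrate for asymmetric flavanone synthesis.

*Comparison.*
- Structure: both plans deliver a C4 handle. The alternative is equal here, and it also reaches the right oxidation level.
- Mechanism: the alternative depends on relative migratory aptitudes that this substitution pattern turns the wrong way. The chosen key step has only one possible regiochemical outcome, and its uncertainty is one of rate.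
- Stereochemistry: the chosen plan carries two robust centres, while the alternative relies on one labile centre.

**Alternative 3:**

*Cut.* C3a–C7a and C6–C7 are cut, and the C7–O bond is traced back to a furan oxygen. The precursor is the anti ethynyl ether A6, with a 2-furyl group on C3 and an O–C≡CH group on C2.

*Forward key step.* Ph3PAuNTf2 would activate the ynol ether, and furan C2 would attack the internal alkyne carbon. The cascade of the gold-catalysed furan–yne phenol synthesis would then end with furan C5 bonded to the terminal alkyne carbon and the oxygen on C7, giving phenol A7.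

*In its favour.*
- Like step 8, it forms ring B and the dihydrofuran ring together from an open-chain stereodiad, so it is equal on that point.
- It should run near room temperature instead of about 200 °C, which is better.
- It is a pure isomerisation.
- It frees the 7-hydroxyl already distinguished from the other phenols.

*Against it here.*
- The ethynyl ether of a secondary, electron-rich benzylic alcohol is difficult to prepare and prone to fragment by a retro-ene path on mild warming.
- A gold-bound ynol ether is a strong electron sink that invites ionisation of the C2–O bond.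
- A7 has hydrogen on C4, so a late directed C–H olefination or a 3-substituted furan would be needed.
- The anti array with a furyl group on C3 needs a stereoselective construction of its own, for which step 5 offers no model.

*Comparison.*
- Structure: the alternative places three of the four ring B substituents, the chosen plan all four.
- Mechanism: the alternative is milder, but its precursor is the more fragile. The chosen precursor is robust at room temperature and at risk only during the heating.
- Step economy: the counts are similar.

Key step: step 8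

Assumption: 22 is used as the free acid; its sodium salt would only need one equivalent less of K2CO3 in step 13.

Remark: the structures of 14 and 16 agree atom for atom and centre for centre with 26. C3 is called R in 10, 14 and 16–18 and S in 19–21, 25 and 26 without any change of geometry, because CH2O ranks below C2 whereas CHO and CO2R rank above it.

Step 1
Reactants: 1 methyl glycolate
Product: 2 methyl 2-[(triisopropylsilyl)oxy]acetate
Conditions: TIPSCl, imidazole, DMF, 0 °C to rt
Reagents that add atoms: chlorotriisopropylsilane, CC(C)[Si](Cl)(C(C)C)C(C)C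
Why: Imidazole-promoted O-silylation of a primary alcohol. The bulky TIPS group is chosen because it must later resist a neighbouring alkoxide (step 7), about 200 °C (step 8) and ICl (step 9).

Step 2
Reactants: 2 methyl 2-[(triisopropylsilyl)oxy]acetate; 3 trimethylsilylacetylene
Product: 5 1-[(triisopropylsilyl)oxy]-4-(trimethylsilyl)but-3-yn-2-one, via lithium (trimethylsilyl)acetylide 4 (not isolated)
Conditions: 3, n-BuLi, THF, −78 °C; BF3·OEt2, −78 °C; then 2, −78 °C; aq NH4Cl
Reagents that add atoms: none
Why: BF3-mediated acylation of a lithium acetylide by an ester (ynone synthesis through an alkynylboron species). The boron-bound tetrahedral adduct should persist at −78 °C, so the ketone is released only on quenching and a second addition is avoided.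

Step 3
Reactants: 5 1-[(triisopropylsilyl)oxy]-4-(trimethylsilyl)but-3-yn-2-one
Product: 6 (S)-1-[(triisopropylsilyl)oxy]-4-(trimethylsilyl)but-3-yn-2-ol
Conditions: Ru[(R,R)-TsNCH(Ph)CH(Ph)NH](p-cymene) (1 mol %), i-PrOH, rt
Reagents that add atoms: none
Why: Noyori asymmetric transfer hydrogenation of a ynone, in which the alkynyl group lies under the cymene ligand and so fixes the face that receives hydride. The (R,R) catalyst gives the spatial arrangement of (R)-4-(trimethylsilyl)but-3-yn-2-ol, which is named S here because CH2OSi outranks the alkynyl group. The preformed base-free amido complex protects the C–Si bond.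

Step 4
Reactants: 6 (S)-1-[(triisopropylsilyl)oxy]-4-(trimethylsilyl)but-3-yn-2-ol
Product: 7 (S)-1-[(triisopropylsilyl)oxy]-4-(trimethylsilyl)but-3-yn-2-yl methanesulfonate
Conditions: MsCl, Et3N, CH2Cl2, −78 to 0 °C
Reagents that add atoms: methanesulfonyl chloride, CS(=O)(=O)Cl
Why: O-sulfonylation; the C–O bond is not touched, so the configuration is retained. The mesylate is used after a short work-up without chromatography.

Step 5
Reactants: 7 (S)-1-[(triisopropylsilyl)oxy]-4-(trimethylsilyl)but-3-yn-2-yl methanesulfonate; 8 3,4-bis(benzyloxy)benzaldehyde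
Product: 10 (1S,2R)-1-[3,4-bis(benzyloxy)phenyl]-2-{[(triisopropylsilyl)oxy]methyl}-4-(trimethylsilyl)but-3-yn-1-ol, via allenylzinc mesylate 9 (not isolated)
Conditions: Pd(OAc)2 (5 mol %), PPh3 (5 mol %), Et2Zn (3 equiv), THF, −78 to −20 °C
Reagents that add atoms: none
Why: Marshall–Tamaru propargylation: zerovalent palladium displaces the mesylate in an anti SN2' sense, Et2Zn takes over the allenyl group with retention to give the (P)-allenylzinc 9, and 9 adds to 8 through a closed SE2' transition state on its zinc-bearing face. The allene axis fixes C3 (the new bond forms on the face opposite to the departed mesylate), and the aryl group turning away from the CH2OTIPS group in the cyclic array fixes C2, which gives the anti (1S,2R) isomer. The aldehyde is present from the start and the temperature is low so that addition outruns loss of silanolate from 9; allenylmetals with a heteroatom on the adjacent carbon are known to add cleanly in the related palladium/indium umpolung of ethynylaziridines.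

Step 6
Reactants: 11 3,4-dichloropyridazine
Product: 12 4-(benzyloxy)-3-chloropyridazine
Conditions: BnOH (1.0 equiv), NaH, THF, 0 °C to rt
Reagents that add atoms: benzyl alcohol, OCc1ccccc1
Why: Nucleophilic aromatic substitution; in 3,4-dihalopyridazines C4, para to N1, is the position that alkoxides and amines attack first. One equivalent at low temperature stops after the first substitution, because the new alkoxy group deactivates the ring.

Step 7
Reactants: 10 (1S,2R)-1-[3,4-bis(benzyloxy)phenyl]-2-{[(triisopropylsilyl)oxy]methyl}-4-(trimethylsilyl)but-3-yn-1-ol; 12 4-(benzyloxy)-3-chloropyridazine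
Product: 14 4-(benzyloxy)-3-{[(1S,2R)-1-[3,4-bis(benzyloxy)phenyl]-2-{[(triisopropylsilyl)oxy]methyl}-4-(trimethylsilyl)but-3-yn-1-yl]oxy}pyridazine, via sodium alkoxide 13 (not isolated)
Conditions: NaH, THF, 0 °C; then 12 (1.3 equiv), 0 to 45 °C
Reagents that add atoms: none
Why: Nucleophilic aromatic substitution at pyridazine C3, alpha to N2; only the O–H bond of 10 is broken, so C2 keeps its configuration. The bulk of TIPS opposes a 1,5 oxygen-to-oxygen silyl shift. The sodium counter-ion, the excess of 12 and the moderate temperature limit attack of the alkoxide on the alkynyl silicon.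

Step 8
Reactants: 14 4-(benzyloxy)-3-{[(1S,2R)-1-[3,4-bis(benzyloxy)phenyl]-2-{[(triisopropylsilyl)oxy]methyl}-4-(trimethylsilyl)but-3-yn-1-yl]oxy}pyridazine
Product: 16 (2S,3R)-7-(benzyloxy)-2-[3,4-bis(benzyloxy)phenyl]-3-{[(triisopropylsilyl)oxy]methyl}-4-(trimethylsilyl)-2,3-dihydrobenzofuran, via bridged diazene 15 (not isolated)
Conditions: 1,3,5-triisopropylbenzene (0.01 M), BHT (cat.), argon, base-washed sealed vessel, 190–210 °C
Reagents that add atoms: none
Why: Intramolecular inverse-electron-demand Diels–Alder reaction of a 1,2-diazine followed by retro-Diels–Alder loss of N2: the alkyne adds across pyridazine C3 and C6, the inner alkyne carbon bonding to C3 (C7a–C3a) and the silylated carbon to C6 (C5–C4), and the bridged diazene 15 expels N2 irreversibly to give the arene 16. The closest known reaction type is the thermal cyclisation of 3-(but-3-ynyloxy)- and 3-(but-3-ynylamino)pyridazines to 2,3-dihydrobenzofurans and indolines. The dihydrofuran ring closes in the fused mode as the tether ring of the [4+2] step (O1, C2, C3, C3a, C7a), and ring B closes as the six-membered cycloaddition ring made of pyridazine C3 to C6 and the two alkyne carbons. No lasting stereocentre is formed, since the two bridgeheads of 15 disappear with N2, and C2 and C3 carry no acidic hydrogen, so the anti array of 14 becomes the trans array of 16. Regiochemistry needs no further control, because the three-atom tether allows only one orientation and the 3,4-placement of the two oxygens then decides where every substituent ends. The selectivity that matters is cycloaddition ahead of thermal cleavage of the benzylic C2–O bond (six-centre elimination towards N2, or ionisation). It is supported by the anti substitution pattern, whose favoured conformer already holds O1 and the alkynyl group gauche with the aryl group anti to the alkyne, and by the non-polar solvent, high dilution and acid-free glass. It is further supported by the lowest workable temperature with a long reaction time, since the cleavage should have the higher activation energy, and by the fact that trimethylsilyl is the smallest usable silyl group and that benzyl and TIPS ethers have no pericyclic escape such as a Claisen shift.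

Step 9
Reactants: 16 (2S,3R)-7-(benzyloxy)-2-[3,4-bis(benzyloxy)phenyl]-3-{[(triisopropylsilyl)oxy]methyl}-4-(trimethylsilyl)-2,3-dihydrobenzofuran
Product: 17 (2S,3R)-7-(benzyloxy)-2-[3,4-bis(benzyloxy)phenyl]-4-iodo-3-{[(triisopropylsilyl)oxy]methyl}-2,3-dihydrobenzofuran
Conditions: ICl (1.05 equiv), CH2Cl2, −78 to −20 °C
Reagents that add atoms: iodine monochloride, ICl
Why: Ipso-iododesilylation (electrophilic aromatic substitution). C4 is para to the 7-benzyloxy group, and the cation formed by ipso attack is stabilised by the beta-silicon effect, so it should be attacked well before any C–H position of the three electron-rich rings when one equivalent is used cold.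

Step 10
Reactants: 17 (2S,3R)-7-(benzyloxy)-2-[3,4-bis(benzyloxy)phenyl]-4-iodo-3-{[(triisopropylsilyl)oxy]methyl}-2,3-dihydrobenzofuran
Product: 18 {(2S,3R)-7-(benzyloxy)-2-[3,4-bis(benzyloxy)phenyl]-4-iodo-2,3-dihydrobenzofuran-3-yl}methanol
Conditions: TBAF, THF, 0 °C to rt
Reagents that add atoms: none
Why: Fluoride cleavage of a silyl ether. It is placed before the fragment union so that the basic fluoride never meets the racemisable alpha-acyloxy ester, and at this stage C3–H is not acidic.

Step 11
Reactants: 18 {(2S,3R)-7-(benzyloxy)-2-[3,4-bis(benzyloxy)phenyl]-4-iodo-2,3-dihydrobenzofuran-3-yl}methanol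
Product: 20 (2S,3S)-7-(benzyloxy)-2-[3,4-bis(benzyloxy)phenyl]-4-iodo-2,3-dihydrobenzofuran-3-carboxylic acid, via aldehyde 19 (not isolated)
Conditions: TEMPO (0.2 equiv), PhI(OAc)2 (2.5 equiv), MeCN–H2O 1:1, rt
Reagents that add atoms: water, O
Why: Oxoammonium (TEMPO/PhI(OAc)2) oxidation of a primary alcohol to the acid in one flask: aldehyde 19 is hydrated and oxidised again. The medium is weakly acidic, so neither epimerisation of C3 nor E1cB loss of O1 is expected, and the trans isomer is in any case the more stable one.

Step 12
Reactants: 20 (2S,3S)-7-(benzyloxy)-2-[3,4-bis(benzyloxy)phenyl]-4-iodo-2,3-dihydrobenzofuran-3-carboxylic acid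
Product: 21 methyl (2S,3S)-7-(benzyloxy)-2-[3,4-bis(benzyloxy)phenyl]-4-iodo-2,3-dihydrobenzofuran-3-carboxylate
Conditions: MeI, KHCO3, DMF, rt
Reagents that add atoms: iodomethane, CI
Why: SN2 O-alkylation of a carboxylate. Hydrogencarbonate is strong enough for the acid and too weak to deprotonate C3–H of the product.

Step 13
Reactants: 22 (R)-3-(3,4-dihydroxyphenyl)lactic acid (danshensu)
Product: 23 benzyl (R)-3-[3,4-bis(benzyloxy)phenyl]-2-hydroxypropanoate
Conditions: BnBr (3.3 equiv), K2CO3, DMF, N2, rt to 40 °C
Reagents that add atoms: benzyl bromide, BrCc1ccccc1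
Why: Williamson ether synthesis on both phenols and carboxylate alkylation in one pot. K2CO3 does not deprotonate the secondary alcohol, which stays free, and the bought stereocentre is not involved.

Step 14
Reactants: 23 benzyl (R)-3-[3,4-bis(benzyloxy)phenyl]-2-hydroxypropanoate
Product: 24 benzyl (R)-2-(acryloyloxy)-3-[3,4-bis(benzyloxy)phenyl]propanoate
Conditions: acryloyl chloride, i-Pr2NEt, CH2Cl2, −20 to 0 °C
Reagents that add atoms: acryloyl chloride, C=CC(=O)Cl
Why: O-acylation of a secondary alcohol with an acid chloride. The C–O bond at the stereocentre is untouched, and the hindered amine at low temperature should not enolise the ester.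

Step 15
Reactants: 21 methyl (2S,3S)-7-(benzyloxy)-2-[3,4-bis(benzyloxy)phenyl]-4-iodo-2,3-dihydrobenzofuran-3-carboxylate; 24 benzyl (R)-2-(acryloyloxy)-3-[3,4-bis(benzyloxy)phenyl]propanoate
Product: 25 methyl (2S,3S)-7-(benzyloxy)-4-[(E)-3-{[(R)-1-(benzyloxy)-3-[3,4-bis(benzyloxy)phenyl]-1-oxopropan-2-yl]oxy}-3-oxoprop-1-en-1-yl]-2-[3,4-bis(benzyloxy)phenyl]-2,3-dihydrobenzofuran-3-carboxylate
Conditions: Pd(OAc)2 (5 mol %), n-Bu4NCl, NaHCO3, DMF, 70 °C
Reagents that add atoms: none
Why: Heck reaction under Jeffery conditions: oxidative addition of the aryl iodide, syn insertion of the acrylate at its terminal carbon and syn beta-hydride elimination give the E cinnamate. Hydrogencarbonate is the only base, so C3 and the alpha-acyloxy centre should hold.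

Step 16
Reactants: 25 methyl (2S,3S)-7-(benzyloxy)-4-[(E)-3-{[(R)-1-(benzyloxy)-3-[3,4-bis(benzyloxy)phenyl]-1-oxopropan-2-yl]oxy}-3-oxoprop-1-en-1-yl]-2-[3,4-bis(benzyloxy)phenyl]-2,3-dihydrobenzofuran-3-carboxylate
Product: 26 monomethyl lithospermate
Conditions: BCl3 (12 equiv), pentamethylbenzene (18 equiv), CH2Cl2, −78 to −30 °C; then aq THF
Reagents that add atoms: none
Why: Lewis-acid debenzylation with a non-basic cation scavenger: BCl3 binds the ether and ester oxygens and the benzyl cations pass to pentamethylbenzene by Friedel–Crafts alkylation. The alkene, the methyl ester and the acyl–oxygen bonds offer no stabilised cation and should remain. Cold BCl3 debenzylation is a known operation on 2-(benzyloxyaryl)-2,3-dihydrobenzofuran-3-carbonyl compounds.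

## Compound list

1 | methyl glycolate | COC(=O)CO | starting material
2 | methyl 2-[(triisopropylsilyl)oxy]acetate | COC(=O)CO[Si](C(C)C)(C(C)C)C(C)C | intermediate
3 | trimethylsilylacetylene | C#C[Si](C)(C)C | starting material
4 | lithium (trimethylsilyl)acetylide | [Li]C#C[Si](C)(C)C | intermediate
5 | 1-[(triisopropylsilyl)oxy]-4-(trimethylsilyl)but-3-yn-2-one | CC(C)[Si](C(C)C)(C(C)C)OCC(=O)C#C[Si](C)(C)C | intermediate
6 | (S)-1-[(triisopropylsilyl)oxy]-4-(trimethylsilyl)but-3-yn-2-ol | CC(C)[Si](C(C)C)(C(C)C)OC[C@@H](O)C#C[Si](C)(C)C | intermediate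
7 | (S)-1-[(triisopropylsilyl)oxy]-4-(trimethylsilyl)but-3-yn-2-yl methanesulfonate | CC(C)[Si](C(C)C)(C(C)C)OC[C@@H](OS(C)(=O)=O)C#C[Si](C)(C)C | intermediate
8 | 3,4-bis(benzyloxy)benzaldehyde | O=Cc1ccc(OCc2ccccc2)c(OCc2ccccc2)c1 | starting material
9 | (P)-{4-[(triisopropylsilyl)oxy]-1-(trimethylsilyl)buta-1,2-dien-1-yl}zinc methanesulfonate | CC(C)[Si](C(C)C)(C(C)C)OCC([H])=[C@]=C([Zn]OS(C)(=O)=O)[Si](C)(C)C | intermediate
10 | (1S,2R)-1-[3,4-bis(benzyloxy)phenyl]-2-{[(triisopropylsilyl)oxy]methyl}-4-(trimethylsilyl)but-3-yn-1-ol (anti) | CC(C)[Si](C(C)C)(C(C)C)OC[C@H]([C@H](O)c1ccc(OCc2ccccc2)c(OCc2ccccc2)c1)C#C[Si](C)(C)C | intermediate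
11 | 3,4-dichloropyridazine | Clc1nnccc1Cl | starting material
12 | 4-(benzyloxy)-3-chloropyridazine | Clc1nnccc1OCc1ccccc1 | intermediate
13 | sodium alkoxide of 10 | CC(C)[Si](C(C)C)(C(C)C)OC[C@H]([C@H]([O-])c1ccc(OCc2ccccc2)c(OCc2ccccc2)c1)C#C[Si](C)(C)C.[Na+] | intermediate
14 | 4-(benzyloxy)-3-{[(1S,2R)-1-[3,4-bis(benzyloxy)phenyl]-2-{[(triisopropylsilyl)oxy]methyl}-4-(trimethylsilyl)but-3-yn-1-yl]oxy}pyridazine | CC(C)[Si](C(C)C)(C(C)C)OC[C@H]([C@H](Oc1nnccc1OCc1ccccc1)c1ccc(OCc2ccccc2)c(OCc2ccccc2)c1)C#C[Si](C)(C)C | intermediate
15 | bridged diazene, the 2,3-diazabicyclo[2.2.2]octatriene cycloadduct of 14 (drawn with the C2 aryl group on the side of the N=N bridge; the other bridgehead isomer would give the same 16) | CC(C)[Si](C(C)C)(C(C)C)OC[C@H]1C2=C([Si](C)(C)C)[C@H]3C=C(OCc4ccccc4)[C@@]2(N=N3)O[C@@H]1c1ccc(OCc2ccccc2)c(OCc2ccccc2)c1 | intermediate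
16 | (2S,3R)-7-(benzyloxy)-2-[3,4-bis(benzyloxy)phenyl]-3-{[(triisopropylsilyl)oxy]methyl}-4-(trimethylsilyl)-2,3-dihydrobenzofuran (trans) | CC(C)[Si](C(C)C)(C(C)C)OC[C@H]1c2c([Si](C)(C)C)ccc(OCc3ccccc3)c2O[C@@H]1c1ccc(OCc2ccccc2)c(OCc2ccccc2)c1 | intermediate
17 | (2S,3R)-7-(benzyloxy)-2-[3,4-bis(benzyloxy)phenyl]-4-iodo-3-{[(triisopropylsilyl)oxy]methyl}-2,3-dihydrobenzofuran | CC(C)[Si](C(C)C)(C(C)C)OC[C@H]1c2c(I)ccc(OCc3ccccc3)c2O[C@@H]1c1ccc(OCc2ccccc2)c(OCc2ccccc2)c1 | intermediate
18 | {(2S,3R)-7-(benzyloxy)-2-[3,4-bis(benzyloxy)phenyl]-4-iodo-2,3-dihydrobenzofuran-3-yl}methanol | OC[C@H]1c2c(I)ccc(OCc3ccccc3)c2O[C@@H]1c1ccc(OCc2ccccc2)c(OCc2ccccc2)c1 | intermediate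
19 | (2S,3S)-7-(benzyloxy)-2-[3,4-bis(benzyloxy)phenyl]-4-iodo-2,3-dihydrobenzofuran-3-carbaldehyde | O=C[C@H]1c2c(I)ccc(OCc3ccccc3)c2O[C@@H]1c1ccc(OCc2ccccc2)c(OCc2ccccc2)c1 | intermediate
20 | (2S,3S)-7-(benzyloxy)-2-[3,4-bis(benzyloxy)phenyl]-4-iodo-2,3-dihydrobenzofuran-3-carboxylic acid | OC(=O)[C@H]1c2c(I)ccc(OCc3ccccc3)c2O[C@@H]1c1ccc(OCc2ccccc2)c(OCc2ccccc2)c1 | intermediate
21 | methyl (2S,3S)-7-(benzyloxy)-2-[3,4-bis(benzyloxy)phenyl]-4-iodo-2,3-dihydrobenzofuran-3-carboxylate | COC(=O)[C@H]1c2c(I)ccc(OCc3ccccc3)c2O[C@@H]1c1ccc(OCc2ccccc2)c(OCc2ccccc2)c1 | intermediate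
22 | (R)-3-(3,4-dihydroxyphenyl)lactic acid (danshensu) | O[C@H](Cc1ccc(O)c(O)c1)C(=O)O | starting material
23 | benzyl (R)-3-[3,4-bis(benzyloxy)phenyl]-2-hydroxypropanoate | O[C@H](Cc1ccc(OCc2ccccc2)c(OCc2ccccc2)c1)C(=O)OCc1ccccc1 | intermediate
24 | benzyl (R)-2-(acryloyloxy)-3-[3,4-bis(benzyloxy)phenyl]propanoate | C=CC(=O)O[C@H](Cc1ccc(OCc2ccccc2)c(OCc2ccccc2)c1)C(=O)OCc1ccccc1 | intermediate
25 | hexabenzyl-protected monomethyl lithospermate (full name in step 15) | COC(=O)[C@H]1c2c(/C=C/C(=O)O[C@H](Cc3ccc(OCc4ccccc4)c(OCc4ccccc4)c3)C(=O)OCc3ccccc3)ccc(OCc3ccccc3)c2O[C@@H]1c1ccc(OCc2ccccc2)c(OCc2ccccc2)c1 | intermediate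
26 | monomethyl lithospermate, (2S,3S) in the dihydrobenzofuran, (R) in the side chain, E alkene | COC(=O)[C@H]1c2c(/C=C/C(=O)O[C@H](Cc3ccc(O)c(O)c3)C(=O)O)ccc(O)c2O[C@@H]1c1ccc(O)c(O)c1 | target

## Step count and least certain steps

Total step count: 16. Longest linear sequence: 13 steps (steps 1–5, 7–12, 15 and 16).

**Step 8 (key step).**

*Risk.* The most likely failure is thermal cleavage of the C2–O bond outrunning the cycloaddition.
- The bond is benzylic to a para-oxygenated ring and leads to a good heteroaryloxy leaving group.
- Two cleavage paths can therefore set in near 200 °C: a six-centre elimination in which N2 takes the C3 hydrogen, or ionisation followed by oxygen-to-nitrogen transfer.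
- At the same time the diene is slowed by two donor oxygens and the dienophile by its silyl group.
- A boron Lewis acid on the two nitrogens is not attractive here, because it would also turn the heteroaryloxy group into a still better leaving group.

*Fallback.* The two ring-forming bonds are kept, and the one retarding group that is not part of the target is removed.
1. Setting out from 14, K2CO3 in MeOH takes off the alkynyl silyl group to give the terminal alkyne ether F1.
2. F1 should cyclise at a lower temperature, through the bridged diazene F2, to the 4-unsubstituted dihydrobenzofuran F3.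
3. TBAF gives the alcohol F4.
4. TEMPO/PhI(OAc)2 in aqueous MeCN leads through the aldehyde F5 to the acid F6.
5. The missing C4 handle is replaced by a carboxylate-directed C–H olefination of F6 with 24 (Pd(OAc)2, Ac-Ile-OH, KHCO3, O2, t-AmylOH, 85 °C). C4 is the only free ortho position, so this gives the cinnamate acid F7.
6. MeI and KHCO3 bring the route back at 25.

**Step 5.**

*Risk.* Three processes threaten it:
- poor facial selectivity at a flat, electron-rich aromatic aldehyde, which erodes the anti preference;
- 1,4-elimination of silanolate from the allenylmetal, since the silyloxy group sits on the carbon next to the reacting terminus;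
- partial racemisation of the allenylpalladium species before transmetalation.

*Fallback.* Allenylmetals are abandoned in favour of an auxiliary-controlled aldol reaction. It sets out from 8.
1. Commercial 4-(trimethylsilyl)but-3-yn-1-ol is oxidised (Jones oxidation) to 4-(trimethylsilyl)but-3-ynoic acid F8.
2. F8 is activated as the pivalic mixed anhydride F9 and joined to lithiated (S)-4-benzyloxazolidin-2-one to give the imide F10.
3. Bu2BOTf and i-Pr2NEt at −78 °C form the Z boron enolate F11.
4. F11 adds to 8 in an Evans syn aldol reaction (Zimmerman–Traxler chair, hydrolytic work-up) to give the adduct F12.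
5. Syn in this aldol chain is the same relative configuration as anti in 10, because the acyl carbon becomes the CH2O arm and the alkynyl group is the alpha substituent.
6. LiBH4 removes the auxiliary and gives the diol F13.
7. TIPSCl and imidazole silylate only the primary hydroxyl, and the route is rejoined at 10.

**Step 7.**

*Risk.* Compound 12 is deactivated by its alkoxy group and needs warming. The alkoxide may therefore attack silicon instead of carbon, with transfer of the alkynyl trimethylsilyl group or migration of TIPS from the primary to the secondary oxygen.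

*Fallback.* The electrophile is changed so that the coupling can run cold. It sets out from 12.
1. NaSMe in THF gives 4-(benzyloxy)-3-(methylsulfanyl)pyridazine F14.
2. Oxone in aqueous MeOH gives 4-(benzyloxy)-3-(methylsulfonyl)pyridazine F15.
3. The sulfinate leaving group of F15 should be displaced by 13 between −40 and 0 °C, and the route is rejoined at 14.

**Step 16.**

*Risk.* The benzyl ester should be the slowest of the six benzyl groups to leave. Forcing it by warming invites three failures: ionisation of the C2–O1 bond by the Lewis acid, capture of the resulting cation by the scavenger, or loss of the C3 proton with ring opening.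

*Fallback.* The carboxyl group is given a far more labile protecting group, so that everything falls at −78 °C. It sets out from 22.
1. 4-Methoxybenzyl chloride and KHCO3 in DMF alkylate only the carboxylate to give the 4-methoxybenzyl ester F16.
2. BnBr and K2CO3 give the bis(benzyl ether) F17.
3. Acryloyl chloride and i-Pr2NEt give the acrylate F18.
4. The Heck reaction of step 15 with 21 gives the protected product F19.
5. BCl3 and pentamethylbenzene, kept at −78 °C, lead to 26.

**Step 2.**

*Risk.* Collapse of the tetrahedral adduct before the quench would allow a second addition of the acetylide. Alternatively, the hindered alpha-silyloxy ester may be acylated incompletely.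

*Fallback.* The acyl transfer is split into two steps. It sets out from 2.
1. MeNH(OMe)·HCl and i-PrMgCl in THF give the Weinreb amide F20.
2. F20 takes up 4 once only, through its chelated adduct, and returns the route at 5.

## Further compounds

F1 | step 8 | 4-(benzyloxy)-3-{[(1S,2R)-1-[3,4-bis(benzyloxy)phenyl]-2-{[(triisopropylsilyl)oxy]methyl}but-3-yn-1-yl]oxy}pyridazine | CC(C)[Si](C(C)C)(C(C)C)OC[C@H]([C@H](Oc1nnccc1OCc1ccccc1)c1ccc(OCc2ccccc2)c(OCc2ccccc2)c1)C#C
F2 | step 8 | bridged diazene from F1 | CC(C)[Si](C(C)C)(C(C)C)OC[C@H]1C2=C[C@H]3C=C(OCc4ccccc4)[C@@]2(N=N3)O[C@@H]1c1ccc(OCc2ccccc2)c(OCc2ccccc2)c1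
F3 | step 8 | (2S,3R)-7-(benzyloxy)-2-[3,4-bis(benzyloxy)phenyl]-3-{[(triisopropylsilyl)oxy]methyl}-2,3-dihydrobenzofuran | CC(C)[Si](C(C)C)(C(C)C)OC[C@H]1c2cccc(OCc3ccccc3)c2O[C@@H]1c1ccc(OCc2ccccc2)c(OCc2ccccc2)c1
F4 | step 8 | {(2S,3R)-7-(benzyloxy)-2-[3,4-bis(benzyloxy)phenyl]-2,3-dihydrobenzofuran-3-yl}methanol | OC[C@H]1c2cccc(OCc3ccccc3)c2O[C@@H]1c1ccc(OCc2ccccc2)c(OCc2ccccc2)c1
F5 | step 8 | (2S,3S)-7-(benzyloxy)-2-[3,4-bis(benzyloxy)phenyl]-2,3-dihydrobenzofuran-3-carbaldehyde | O=C[C@H]1c2cccc(OCc3ccccc3)c2O[C@@H]1c1ccc(OCc2ccccc2)c(OCc2ccccc2)c1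
F6 | step 8 | (2S,3S)-7-(benzyloxy)-2-[3,4-bis(benzyloxy)phenyl]-2,3-dihydrobenzofuran-3-carboxylic acid | OC(=O)[C@H]1c2cccc(OCc3ccccc3)c2O[C@@H]1c1ccc(OCc2ccccc2)c(OCc2ccccc2)c1
F7 | step 8 | C3 carboxylic acid corresponding to 25 | OC(=O)[C@H]1c2c(/C=C/C(=O)O[C@H](Cc3ccc(OCc4ccccc4)c(OCc4ccccc4)c3)C(=O)OCc3ccccc3)ccc(OCc3ccccc3)c2O[C@@H]1c1ccc(OCc2ccccc2)c(OCc2ccccc2)c1
F8 | step 5 | 4-(trimethylsilyl)but-3-ynoic acid | C[Si](C)(C)C#CCC(=O)O
F9 | step 5 | pivalic 4-(trimethylsilyl)but-3-ynoic anhydride | CC(C)(C)C(=O)OC(=O)CC#C[Si](C)(C)C
F10 | step 5 | (S)-4-benzyl-3-[4-(trimethylsilyl)but-3-ynoyl]oxazolidin-2-one | C[Si](C)(C)C#CCC(=O)N1C(=O)OC[C@@H]1Cc1ccccc1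
F11 | step 5 | Z dibutylboron enolate of F10 | CCCCB(CCCC)O/C(=C\C#C[Si](C)(C)C)N1C(=O)OC[C@@H]1Cc1ccccc1
F12 | step 5 | (S)-4-benzyl-3-{(2S,3S)-3-[3,4-bis(benzyloxy)phenyl]-3-hydroxy-2-[(trimethylsilyl)ethynyl]propanoyl}oxazolidin-2-one | O=C1OC[C@H](Cc2ccccc2)N1C(=O)[C@@H](C#C[Si](C)(C)C)[C@H](O)c1ccc(OCc2ccccc2)c(OCc2ccccc2)c1
F13 | step 5 | (1S,2R)-1-[3,4-bis(benzyloxy)phenyl]-2-[(trimethylsilyl)ethynyl]propane-1,3-diol | OC[C@H]([C@H](O)c1ccc(OCc2ccccc2)c(OCc2ccccc2)c1)C#C[Si](C)(C)C
F14 | step 7 | 4-(benzyloxy)-3-(methylsulfanyl)pyridazine | CSc1nnccc1OCc1ccccc1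
F15 | step 7 | 4-(benzyloxy)-3-(methylsulfonyl)pyridazine | CS(=O)(=O)c1nnccc1OCc1ccccc1
F16 | step 16 | 4-methoxybenzyl (R)-3-(3,4-dihydroxyphenyl)-2-hydroxypropanoate | O[C@H](Cc1ccc(O)c(O)c1)C(=O)OCc1ccc(OC)cc1
F17 | step 16 | 4-methoxybenzyl (R)-3-[3,4-bis(benzyloxy)phenyl]-2-hydroxypropanoate | O[C@H](Cc1ccc(OCc2ccccc2)c(OCc2ccccc2)c1)C(=O)OCc1ccc(OC)cc1
F18 | step 16 | 4-methoxybenzyl (R)-2-(acryloyloxy)-3-[3,4-bis(benzyloxy)phenyl]propanoate | C=CC(=O)O[C@H](Cc1ccc(OCc2ccccc2)c(OCc2ccccc2)c1)C(=O)OCc1ccc(OC)cc1
F19 | step 16 | analogue of 25 with a 4-methoxybenzyl ester in place of the benzyl ester | COC(=O)[C@H]1c2c(/C=C/C(=O)O[C@H](Cc3ccc(OCc4ccccc4)c(OCc4ccccc4)c3)C(=O)OCc3ccc(OC)cc3)ccc(OCc3ccccc3)c2O[C@@H]1c1ccc(OCc2ccccc2)c(OCc2ccccc2)c1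
F20 | step 2 | N-methoxy-N-methyl-2-[(triisopropylsilyl)oxy]acetamide | CON(C)C(=O)CO[Si](C(C)C)(C(C)C)C(C)C
A1 | alternative 1 | 1-iodo-2-(methoxymethoxy)benzene | COCOc1ccccc1I
A2 | alternative 1 | methyl (2R,3R)-3-(2,2-dimethyl-1,3-benzodioxol-5-yl)oxirane-2-carboxylate (cis) | COC(=O)[C@@H]1O[C@@H]1c1ccc2OC(C)(C)Oc2c1
A3 | alternative 1 | methyl (2S,3S)-2-(2,2-dimethyl-1,3-benzodioxol-5-yl)-7-(methoxymethoxy)-2,3-dihydrobenzofuran-3-carboxylate (trans) | COC(=O)[C@H]1c2cccc(OCOC)c2O[C@@H]1c1ccc2OC(C)(C)Oc2c1
A4 | alternative 2 | (2S)-8-acetoxy-5-bromo-2-(3,4-diacetoxyphenyl)chroman-4-one | CC(=O)Oc1ccc(Br)c2C(=O)C[C@H](Oc12)c1ccc(OC(C)=O)c(OC(C)=O)c1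
A5 | alternative 2 | methyl (2S,3S)-7-acetoxy-4-bromo-2-(3,4-diacetoxyphenyl)-2,3-dihydrobenzofuran-3-carboxylate (trans) | COC(=O)[C@H]1c2c(Br)ccc(OC(C)=O)c2O[C@@H]1c1ccc(OC(C)=O)c(OC(C)=O)c1
A6 | alternative 3 | anti-2-{1-[3,4-bis(benzyloxy)phenyl]-1-(ethynyloxy)-3-[(triisopropylsilyl)oxy]propan-2-yl}furan | CC(C)[Si](C(C)C)(C(C)C)OC[C@H]([C@H](OC#C)c1ccc(OCc2ccccc2)c(OCc2ccccc2)c1)c1ccco1
A7 | alternative 3 | (2S,3R)-2-[3,4-bis(benzyloxy)phenyl]-3-{[(triisopropylsilyl)oxy]methyl}-2,3-dihydrobenzofuran-7-ol (trans) | CC(C)[Si](C(C)C)(C(C)C)OC[C@H]1c2cccc(O)c2O[C@@H]1c1ccc(OCc2ccccc2)c(OCc2ccccc2)c1
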